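**Plan**
1. The cinnamate is cut at Cα=Cβ (Horner–Wadsworth–Emmons) and at the ester C–O, and the C6 carbinol is taken back to a ketone; this exposes the aldol pattern C4(OH)–C5(H)–C6(=O) that straddles the ring fusion.
2. That pattern is the retron of a semipinacol shift: the ring-fusion bond C5–C10 is cut and C10 is returned to C6, which turns the trans-decalin into a cis-fused bicyclo[5.3.0]decane (cyclopentane C6–C10 fused to a cycloheptane) with a tertiary OH on C6 next to a C4–C5 epoxide.
3. The seven-membered ring is then cut at C4=C5 (RCM), C5–C6 (vinyl addition) and C1–C10 (enolate alkylation), back to a cyclopentenyl formate obtained from (R)-limonene by ring contraction.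
4. Forward: the cyclopentane comes first, the cycloheptene is closed on it by RCM, and one 1,2-shift then makes ring B (five to six) and ring A (seven to six) together; the acyl group is built last.
5. Stereochemistry: C7 is bought with limonene; C10 (alkylation anti to i-Pr), the C6 carbinol (addition anti to i-Pr and CH3), the epoxide (OH-directed), C5 (inversion in the shift, C4 carried through) and the C6–OH (hydride from the α face) are relayed from it.

Key step: step 10

Remark: atom numbers are eudesmane numbers (C1–C3 ring-A CH2, C4 carbinol, C5 ring-fusion CH, C6 oxygenated CH, C7 isopropyl-bearing CH, C8/C9 CH2, C10 quaternary C, C15 = 4-CH3) and are kept for all intermediates; β is the face of the 10-CH3.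
Remark: C4 of (R)-(+)-limonene becomes C7 (S) of the target; ozonide 3 is taken as a mixture of epimers at its two acetal carbons, both of which give 4.

Step 1
Reactants: 1 (R)-(+)-limonene
Product: 2 (R)-(+)-p-menth-1-ene
Conditions: H2 (1 atm), RhCl(PPh3)3 (cat.), benzene–EtOH, rt
Reagents that add atoms: none
Why: Chemoselective homogeneous hydrogenation should reduce only the 1,1-disubstituted isopropenyl alkene and leave the trisubstituted ring alkene and the stereocentre untouched.

Step 2
Reactants: 2 (R)-(+)-p-menth-1-ene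
Product: 4 (3R)-6-oxo-3-(propan-2-yl)heptanal, via secondary ozonide 3 (not isolated)
Conditions: O3, CH2Cl2, −78 °C; then Me2S, −78 °C → rt
Reagents that add atoms: ozone [O-][O+]=O
Why: Ozonolysis with reductive work-up cleaves the only C=C to the keto aldehyde, and the stereocentre is not α to either carbonyl, so it cannot epimerise.

Step 3
Reactants: 4 (3R)-6-oxo-3-(propan-2-yl)heptanal
Product: 5 (5S)-2-methyl-5-(propan-2-yl)cyclopent-1-ene-1-carbaldehyde
Conditions: piperidine (cat.), AcOH (cat.), benzene, reflux with removal of water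
Reagents that add atoms: none
Why: Enamine-mediated intramolecular aldol condensation of the aldehyde α-carbon onto the methyl ketone should close the five-membered ring and give the tetrasubstituted enal, the known regiochemistry under amine/acid catalysis.

Step 4
Reactants: 5 (5S)-2-methyl-5-(propan-2-yl)cyclopent-1-ene-1-carbaldehyde
Product: 6 (5S)-2-methyl-5-(propan-2-yl)cyclopent-1-en-1-yl formate
Conditions: mCPBA (1.05 equiv), Na2HPO4, CH2Cl2, 0 °C
Reagents that add atoms: mCPBA OOC(=O)c1cccc(Cl)c1
Why: Baeyer–Villiger oxidation of the enal with migration of the electron-rich alkenyl carbon should give the enol formate, which fixes the enol double bond between C6 and C10.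

Step 5
Reactants: 7 4-methylpent-4-en-1-ol
Product: 8 5-iodo-2-methylpent-1-ene
Conditions: I2, PPh3, imidazole, CH2Cl2, 0 °C → rt
Reagents that add atoms: iodine II
Why: Appel iodination of the primary alcohol; the 1,1-disubstituted alkene is inert to these conditions.

Step 6
Reactants: 6 (5S)-2-methyl-5-(propan-2-yl)cyclopent-1-en-1-yl formate, 8 5-iodo-2-methylpent-1-ene
Product: 10 (2R,5S)-2-methyl-2-(4-methylpent-4-en-1-yl)-5-(propan-2-yl)cyclopentan-1-one, via lithium enolate 9 (not isolated)
Conditions: MeLi (2.1 equiv), THF, 0 °C (6 added to MeLi); then 8, DMPU, −40 °C → rt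
Reagents that add atoms: none
Why: Cleavage of the enol ester by MeLi should give the regiodefined tetrasubstituted lithium enolate, and its C-alkylation on the face anti to the neighbouring α'-isopropyl group sets the quaternary C10 with CH3 cis to i-Pr (enolate alkylation under 1,3-induction).

Step 7
Reactants: 10 (2R,5S)-2-methyl-2-(4-methylpent-4-en-1-yl)-5-(propan-2-yl)cyclopentan-1-one
Product: 11 (1R,2R,5S)-1-ethenyl-2-methyl-2-(4-methylpent-4-en-1-yl)-5-(propan-2-yl)cyclopentan-1-ol
Conditions: vinylMgBr, anhydrous CeCl3, THF, −78 → 0 °C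
Reagents that add atoms: vinylmagnesium bromide C=C[Mg]Br
Why: Organocerium 1,2-addition (little enolisation of the hindered ketone) should occur on the face opposite i-Pr and 10-CH3, so vinyl ends cis to the pentenyl chain and the new C6–OH cis to i-Pr and CH3 (steric approach control).

Step 8
Reactants: 11 (1R,2R,5S)-1-ethenyl-2-methyl-2-(4-methylpent-4-en-1-yl)-5-(propan-2-yl)cyclopentan-1-ol
Product: 12 (3S,3aS,8aR)-5,8a-dimethyl-3-(propan-2-yl)-1,2,3,3a,6,7,8,8a-octahydroazulen-3a-ol
Conditions: Ru catalyst HG-II [(H2IMes)Cl2Ru=CH(2-i-PrO-C6H4)] (5 mol %), toluene (5 mM), 80 °C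
Reagents that add atoms: none
Why: Ring-closing metathesis of the vinyl group with the cis-disposed 1,1-disubstituted alkene should close the trisubstituted cycloheptene (C4=C5) with loss of ethene and without touching a stereocentre.

Step 9
Reactants: 12 (3S,3aS,8aR)-5,8a-dimethyl-3-(propan-2-yl)-1,2,3,3a,6,7,8,8a-octahydroazulen-3a-ol
Product: 13 4,5-epoxy-5,8a-dimethyl-3-(propan-2-yl)decahydroazulen-3a-ol with oxirane O, 3a-OH, 8a-CH3 and 3-i-Pr all cis
Conditions: VO(acac)2 (5 mol %), t-BuOOH (1.5 equiv), toluene, 0 °C → rt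
Reagents that add atoms: tert-butyl hydroperoxide CC(C)(C)OO
Why: Hydroxyl-directed vanadium-catalysed epoxidation of the tertiary allylic alcohol should deliver oxygen to the face of the OH and so set C4 and C5 (syn epoxy alcohol).

Step 10
Reactants: 13 4,5-epoxy-5,8a-dimethyl-3-(propan-2-yl)decahydroazulen-3a-ol
Product: 14 (2S,4aR,8S,8aR)-8-hydroxy-4a,8-dimethyl-2-(propan-2-yl)octahydronaphthalen-1(2H)-one
Conditions: ZnBr2 (1.2 equiv), CH2Cl2, −20 °C → rt
Reagents that add atoms: none
Why: Zn(II) should bind the tertiary hydroxyl and the syn oxirane oxygen as a five-membered chelate, and as the C5–O bond lengthens, the ring-fusion bond C6–C10, held anti to it by the chelate, shifts from C6 to C5 while C6 becomes the carbonyl carbon. The closest known reaction type is the Lewis-acid semipinacol rearrangement of tertiary 2,3-epoxy alcohols to β-hydroxy ketones, including its ring-contracting cases on cyclic epoxy alcohols, and the ring-fusion-bond shift of bicyclic cis-diol monosulfonates. The single new bond C5–C10 closes both six-membered rings by an intramolecular SN2-type opening of the oxirane at C5 through a bridged three-centre transition state: the cycloheptane loses C6 and becomes ring A, the cyclopentane gains C5 and becomes ring B. C5 is inverted because C10 enters anti to the leaving oxygen, which gives the trans ring fusion (H-5 α); C10 migrates with retention, C4 keeps the configuration from the directed epoxidation and emerges as the axial 4β-carbinol, and C7 is untouched and is in any case the equatorial, thermodynamically preferred configuration next to the new ketone. The step needs migration of C10 and not C7, and cleavage of C5–O and not of the tertiary C4–O. The chelate puts C7 gauche to the breaking bond, C10 is the better migrating group (quaternary), the shift turns a cis-bicyclo[5.3.0]decane into a trans-decalin and is pushed by the carbinol oxygen, whereas ionisation at C4 has no such assistance.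

Step 11
Reactants: 14 (2S,4aR,8S,8aR)-8-hydroxy-4a,8-dimethyl-2-(propan-2-yl)octahydronaphthalen-1(2H)-one
Product: 15 (1R,2S,4aR,8S,8aS)-4a,8-dimethyl-2-(propan-2-yl)decahydronaphthalene-1,8-diol
Conditions: NaBH4, MeOH–CH2Cl2, −20 → 0 °C
Reagents that add atoms: none
Why: The β face of the C6 ketone is screened by the axial 10-CH3 and the axial 4β-OH, so hydride should enter from the α face and give the axial 6β-alcohol (the sense seen with 6-oxo-5α-steroids).

Step 12
Reactants: 15 (1R,2S,4aR,8S,8aS)-4a,8-dimethyl-2-(propan-2-yl)decahydronaphthalene-1,8-diol, 16 2-(diethoxyphosphoryl)acetic acid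
Product: 17 (1R,2S,4aR,8S,8aS)-8-hydroxy-4a,8-dimethyl-2-(propan-2-yl)decahydronaphthalen-1-yl 2-(diethoxyphosphoryl)acetate
Conditions: DCC, DMAP (cat.), CH2Cl2, 0 °C → rt
Reagents that add atoms: none
Why: Steglich esterification should acylate the secondary 6-OH only, since the tertiary 4-OH is unreactive under these conditions.

Step 13
Reactants: 17 (1R,2S,4aR,8S,8aS)-8-hydroxy-4a,8-dimethyl-2-(propan-2-yl)decahydronaphthalen-1-yl 2-(diethoxyphosphoryl)acetate, 18 3-hydroxybenzaldehyde
Product: 19 (1R,2S,4aR,8S,8aS)-8-hydroxy-4a,8-dimethyl-2-(propan-2-yl)decahydronaphthalen-1-yl (2E)-3-(3-hydroxyphenyl)prop-2-enoate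
Conditions: LiCl, DBU (2.5 equiv), MeCN, rt
Reagents that add atoms: none
Why: Horner–Wadsworth–Emmons olefination with a stabilised phosphonate should give the (E)-cinnamate, and the free meta-phenol is tolerated because its phenoxide is not conjugated with the aldehyde.

**Compound list**
1 | (R)-(+)-limonene, (4R)-1-methyl-4-(prop-1-en-2-yl)cyclohex-1-ene | CC1=CC[C@@H](CC1)C(C)=C | starting material
2 | (R)-(+)-p-menth-1-ene, (4R)-1-methyl-4-(propan-2-yl)cyclohex-1-ene | CC1=CC[C@@H](CC1)C(C)C | intermediate
3 | secondary ozonide of 2, (4R)-1-methyl-4-(propan-2-yl)-7,8,9-trioxabicyclo[4.2.1]nonane, formed in the flask | CC12CC[C@H](CC(OO1)O2)C(C)C | intermediate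
4 | (3R)-6-oxo-3-(propan-2-yl)heptanal | O=CC[C@@H](CCC(C)=O)C(C)C | intermediate
5 | (5S)-2-methyl-5-(propan-2-yl)cyclopent-1-ene-1-carbaldehyde | O=CC1=C(C)CC[C@H]1C(C)C | intermediate
6 | (5S)-2-methyl-5-(propan-2-yl)cyclopent-1-en-1-yl formate | O=COC1=C(C)CC[C@H]1C(C)C | intermediate
7 | 4-methylpent-4-en-1-ol | C=C(C)CCCO | starting material
8 | 5-iodo-2-methylpent-1-ene | C=C(C)CCCI | intermediate
9 | lithium (5S)-2-methyl-5-(propan-2-yl)cyclopent-1-en-1-olate, formed in the flask | [Li]OC1=C(C)CC[C@H]1C(C)C | intermediate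
10 | (2R,5S)-2-methyl-2-(4-methylpent-4-en-1-yl)-5-(propan-2-yl)cyclopentan-1-one (CH3 cis to i-Pr) | CC(C)[C@@H]1CC[C@@](C)(CCCC(C)=C)C1=O | intermediate
11 | (1R,2R,5S)-1-ethenyl-2-methyl-2-(4-methylpent-4-en-1-yl)-5-(propan-2-yl)cyclopentan-1-ol (OH, CH3 and i-Pr cis) | CC(C)[C@@H]1CC[C@@](C)(CCCC(C)=C)[C@@]1(O)C=C | intermediate
12 | (3S,3aS,8aR)-5,8a-dimethyl-3-(propan-2-yl)-1,2,3,3a,6,7,8,8a-octahydroazulen-3a-ol (cis-fused; OH, angular CH3 and i-Pr on one face) | CC(C)[C@@H]1CC[C@@]2(C)CCCC(C)=C[C@@]12O | intermediate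
13 | 4,5-epoxy-5,8a-dimethyl-3-(propan-2-yl)decahydroazulen-3a-ol (azulene numbering; oxirane O, 3a-OH, 8a-CH3 and 3-i-Pr all cis) | CC(C)[C@@H]1CC[C@@]2(C)CCC[C@]3(C)O[C@@H]3[C@@]12O | intermediate
14 | (2S,4aR,8S,8aR)-8-hydroxy-4a,8-dimethyl-2-(propan-2-yl)octahydronaphthalen-1(2H)-one (4β-hydroxy-5α-eudesman-6-one) | CC(C)[C@@H]1CC[C@@]2(C)CCC[C@](C)(O)[C@@H]2C1=O | intermediate
15 | (1R,2S,4aR,8S,8aS)-4a,8-dimethyl-2-(propan-2-yl)decahydronaphthalene-1,8-diol (5α-eudesmane-4β,6β-diol) | CC(C)[C@@H]1CC[C@@]2(C)CCC[C@](C)(O)[C@@H]2[C@@H]1O | intermediate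
16 | 2-(diethoxyphosphoryl)acetic acid | CCOP(=O)(CC(=O)O)OCC | starting material
17 | (1R,2S,4aR,8S,8aS)-8-hydroxy-4a,8-dimethyl-2-(propan-2-yl)decahydronaphthalen-1-yl 2-(diethoxyphosphoryl)acetate | CC(C)[C@@H]1CC[C@@]2(C)CCC[C@](C)(O)[C@@H]2[C@@H]1OC(=O)CP(=O)(OCC)OCC | intermediate
18 | 3-hydroxybenzaldehyde | O=Cc1cccc(O)c1 | starting material
19 | (1R,2S,4aR,8S,8aS)-8-hydroxy-4a,8-dimethyl-2-(propan-2-yl)decahydronaphthalen-1-yl (2E)-3-(3-hydroxyphenyl)prop-2-enoate | CC(C)[C@@H]1CC[C@@]2(C)CCC[C@](C)(O)[C@@H]2[C@@H]1OC(=O)/C=C/c1cccc(O)c1 | target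

**Step count:** 13 steps in total; the longest linear sequence is 12 steps (steps 1–4 and 6–13).

**Steps most likely to fail**

Step 10. The oxirane may ionise at the tertiary carbon C4 (followed by hydride shift or elimination) faster than the assisted shift to the secondary carbon C5, or C7 may migrate in place of C10. The fallback sets out from 13 and returns at 15; it moves the leaving group to a position where only C5 can ionise and installs the C4 carbinol afterwards. Isomerisation of 13 with diethylaluminium 2,2,6,6-tetramethylpiperidide (toluene, 0 °C) should remove a C15 proton and give the exocyclic allylic cis-diol 8a-methyl-5-methylidene-3-(propan-2-yl)octahydroazulene-3a,4(1H)-diol F1. Mesylation of its secondary allylic hydroxyl (MsCl, Et3N, CH2Cl2, −20 °C) gives the allylic mesylate F2. KOt-Bu (THF, 0 °C) should then trigger the pinacol-type shift of the ring-fusion bond, known for bicyclic cis-diol monosulfonates, to 5α-eudesm-4(15)-en-6-one F3. NaBH4 should reduce this from the α face to 5α-eudesm-4(15)-en-6β-ol F4. Ozonolysis (O3; Me2S) gives 6β-hydroxy-15-nor-5α-eudesman-4-one F5, and excess MeMgBr (THF, −78 °C), attacking the 4-ketone from the equatorial α side, gives 15.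

Step 6. C-alkylation of the hindered tetrasubstituted enolate by the unactivated iodide may be slow, proton exchange between enolate and product may erode the configuration at C7, or facial selectivity may be insufficient. The fallback sets out from 6 and returns at 10; it uses an allyl electrophile delivered by palladium and completes the side chain by cross-coupling. Enolate 9 is trapped with allyl chloroformate to give allyl (5S)-2-methyl-5-(propan-2-yl)cyclopent-1-en-1-yl carbonate F6. Pd(PPh3)4 (THF, rt) effects the decarboxylative Tsuji–Trost allylation, again anti to i-Pr, to (2S,5S)-2-methyl-2-(prop-2-en-1-yl)-5-(propan-2-yl)cyclopentan-1-one F7. Hydroboration of the allyl group with 9-BBN gives the B-alkyl-9-borabicyclo[3.3.1]nonane F8, which is coupled in the same flask with 2-bromopropene (PdCl2(dppf), K3PO4, DMF–H2O, Suzuki–Miyaura) to give 10.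

Step 12. The crowded axial 6-hydroxyl (next to i-Pr, syn-axial to 10-CH3 and 4-OH) may not be acylated, or the DCC adduct may rearrange to the N-acylurea first. The fallback sets out from 15 and returns at 17. Acylation with the small, more reactive bromoacetyl bromide (pyridine, CH2Cl2, −20 °C) gives (1R,2S,4aR,8S,8aS)-8-hydroxy-4a,8-dimethyl-2-(propan-2-yl)decahydronaphthalen-1-yl bromoacetate F9, and an Arbuzov reaction with P(OEt)3 (neat, 90 °C) then gives 17.

**Further compounds**
F1 | step 10 | 8a-methyl-5-methylidene-3-(propan-2-yl)octahydroazulene-3a,4(1H)-diol (3a-OH, 4-OH, 8a-CH3 and 3-i-Pr all cis) | CC(C)[C@@H]1CC[C@@]2(C)CCCC(=C)[C@H](O)[C@@]12O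
F2 | step 10 | 4-O-methanesulfonate of F1 | CC(C)[C@@H]1CC[C@@]2(C)CCCC(=C)[C@H](OS(C)(=O)=O)[C@@]12O
F3 | step 10 | 5α-eudesm-4(15)-en-6-one, (2S,4aR,8aS)-4a-methyl-8-methylidene-2-(propan-2-yl)octahydronaphthalen-1(2H)-one | CC(C)[C@@H]1CC[C@@]2(C)CCCC(=C)[C@@H]2C1=O
F4 | step 10 | 5α-eudesm-4(15)-en-6β-ol | CC(C)[C@@H]1CC[C@@]2(C)CCCC(=C)[C@@H]2[C@@H]1O
F5 | step 10 | 6β-hydroxy-15-nor-5α-eudesman-4-one | CC(C)[C@@H]1CC[C@@]2(C)CCCC(=O)[C@@H]2[C@@H]1O
F6 | step 6 | allyl (5S)-2-methyl-5-(propan-2-yl)cyclopent-1-en-1-yl carbonate | C=CCOC(=O)OC1=C(C)CC[C@H]1C(C)C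
F7 | step 6 | (2S,5S)-2-methyl-2-(prop-2-en-1-yl)-5-(propan-2-yl)cyclopentan-1-one | CC(C)[C@@H]1CC[C@@](C)(CC=C)C1=O
F8 | step 6 | (2R,5S)-2-[3-(9-borabicyclo[3.3.1]nonan-9-yl)propyl]-2-methyl-5-(propan-2-yl)cyclopentan-1-one | CC(C)[C@@H]1CC[C@@](C)(CCCB2C3CCCC2CCC3)C1=O
F9 | step 12 | (1R,2S,4aR,8S,8aS)-8-hydroxy-4a,8-dimethyl-2-(propan-2-yl)decahydronaphthalen-1-yl bromoacetate | CC(C)[C@@H]1CC[C@@]2(C)CCC[C@](C)(O)[C@@H]2[C@@H]1OC(=O)CBr
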